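**Retrosynthetic overview**

1. Target ⇐ acetylation of the 8,15-diol ⇐ Zr-catalysed carboalumination/formaldehyde trapping of a terminal alkyne (sets 13E) ⇐ methyl addition to an 8-ketone (sets C8) ⇐ a cis-fused 1-decalone.
2. Key disconnection: bonds C8–C9 and C5–C10 of that decalone ⇐ a monocyclic cyclopentyl silyl ether, by a pinacol-terminated Prins cyclisation. Ring B closes, and ring A (C10, C1, C2, C3, C4, C5) grows from the cyclopentane C1–C2–C3–C4–C5 by insertion of C10 between C1 and C5.
3. Enabling feature: the quaternary C10 of ring A lies between C5 and C1, and C1 is a bare CH2 in the target. C1 can therefore carry a temporary silyloxy group next to the C10=C9 alkene, which drives the shift and leaves as a ketone (removed by Wolff–Kishner reduction). C5 carries the C6–C7–C8 acetal chain.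
4. The cyclopentyl silyl ether ⇐ a 2-substituted 3,3-dimethylcyclopentanone + an E vinyl iodide (from hex-4-yn-1-ol). The ketone ⇐ (R)-2-allyl-3,3-dimethylcyclopentanone ⇐ 3-methylcyclopentenone, Me2CuLi and allyl chloroformate, then Pd-catalysed decarboxylative asymmetric allylation (sets C5).
5. Ring order: cyclopentane (bought) → ring B closed and ring A grown in one operation.

Key step: step 9

**Remarks on the chemistry**

- Reading of the target: the SMILES defines (5R,8S,9R,10S), a cis-fused decalin with 5-H, the C10 methyl, the C9 chain and the 8-OH all on one face. Labdane numbering is used; β means the face of the C10 methyl.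
- The ligand in step 2 is used as the enantiomer that furnishes (R)-5.

**Route**

Step 1
Reactants: 1 3-methylcyclopent-2-en-1-one; 2 allyl chloroformate
Product: 4 allyl 3,3-dimethylcyclopent-1-en-1-yl carbonate, via lithium enolate 3 (not isolated)
Conditions: Me2CuLi (from MeLi, CuI), Et2O, 0 °C; then 2, THF/HMPA, −78 °C to rt
Reagents that add atoms: methyllithium, C[Li] (delivered as Me2CuLi)
Why: Cuprate conjugate addition creates the gem-dimethyl carbon and gives the lithium enolate regiospecifically on that side, and O-acylation by the chloroformate in THF/HMPA should trap it as the allyl enol carbonate (1,4-addition/enolate trapping that joins three components).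

Step 2
Reactants: 4 allyl 3,3-dimethylcyclopent-1-en-1-yl carbonate
Product: 5 (2R)-2-allyl-3,3-dimethylcyclopentan-1-one
Conditions: Pd2(dba)3·CHCl3 (cat.), trans-N,N'-(9,10-dihydro-9,10-ethanoanthracene-11,12-diyl)bis[2-(diphenylphosphino)benzamide] (cat.; the antipode that gives (R)-5), 1,4-dioxane, 23 °C
Reagents that add atoms: none
Why: Tsuji–Trost-type decarboxylative asymmetric allylic alkylation: ionisation and loss of CO2 give a π-allylpalladium enolate ion pair that recombines at carbon inside the chiral ligand pocket, which should set C5 as R under neutral conditions that do not enolise the product.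

Step 3
Reactants: 5 (2R)-2-allyl-3,3-dimethylcyclopentan-1-one
Product: 6 3-[(1R)-2,2-dimethyl-5-oxocyclopentyl]propanal
Conditions: PdCl2(PhCN)2, CuCl2·2H2O, AgNO2 (each cat.), O2 (1 atm), t-BuOH/MeNO2 15:1, rt
Reagents that add atoms: dioxygen, O=O
Why: The nitrite-modified, aldehyde-selective Wacker oxidation delivers oxygen to the terminal carbon of the unbiased monosubstituted alkene, and the neutral conditions should leave the ketone and C5 untouched.

Step 4
Reactants: 6 3-[(1R)-2,2-dimethyl-5-oxocyclopentyl]propanal
Product: 7 (2R)-2-[3,3-bis(benzyloxy)propyl]-3,3-dimethylcyclopentan-1-one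
Conditions: PhCH2OSiMe3 (2.2 equiv), Me3SiOTf (cat.), CH2Cl2, −78 °C
Reagents that add atoms: benzyloxytrimethylsilane, C[Si](C)(C)OCc1ccccc1
Why: Silyl-triflate-catalysed acetalisation with the benzyl silyl ether is fast for the aldehyde at −78 °C and should leave the hindered α-branched cyclopentanone free for step 7.

Step 5
Reactants: 8 hex-4-yn-1-ol
Product: 9 [(hex-4-yn-1-yloxy)methyl]benzene
Conditions: NaH, PhCH2Br, Bu4NI (cat.), THF, 0 °C to rt
Reagents that add atoms: benzyl bromide, BrCc1ccccc1
Why: Williamson ether synthesis protects the primary alcohol as a benzyl ether that survives organolithium, Lewis acid and Wolff–Kishner conditions.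

Step 6
Reactants: 9 [(hex-4-yn-1-yloxy)methyl]benzene
Product: 11 {[(4E)-5-iodohex-4-en-1-yl]oxy}methylbenzene, via alkenylzirconocene chloride 10 (not isolated)
Conditions: Cp2Zr(H)Cl (2 equiv), THF, 50 °C; then I2, 0 °C
Reagents that add atoms: iodine, II
Why: Hydrozirconation adds H–Zr syn across the 2-alkyne with zirconium on the less hindered methyl-bearing carbon (excess reagent equilibrates the regioisomers), and iodinolysis with retention should give the E vinyl iodide with iodine trans to the chain.

Step 7
Reactants: 11 {[(4E)-5-iodohex-4-en-1-yl]oxy}methylbenzene; 7 (2R)-2-[3,3-bis(benzyloxy)propyl]-3,3-dimethylcyclopentan-1-one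
Product: 14 (1S,2R)-1-[(2E)-6-(benzyloxy)hex-2-en-2-yl]-2-[3,3-bis(benzyloxy)propyl]-3,3-dimethylcyclopentan-1-ol, via alkenyllithium 12 (not isolated), via alkenylcerium dichloride 13 (not isolated)
Conditions: 11, t-BuLi (2 equiv), Et2O, −78 °C; CeCl3, THF, −78 °C; then 7, −78 to −40 °C; aq. NH4Cl
Reagents that add atoms: none
Why: Iodine–lithium exchange with retention of alkene geometry, transmetalation to the weakly basic organocerium and 1,2-addition to the enolisable ketone, mainly anti to the C5 chain, should give the tertiary allylic alcohol; the configuration at C1 is of no consequence because C1 becomes a carbonyl carbon in step 9.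

Step 8
Reactants: 14 (1S,2R)-1-[(2E)-6-(benzyloxy)hex-2-en-2-yl]-2-[3,3-bis(benzyloxy)propyl]-3,3-dimethylcyclopentan-1-ol
Product: 15 trimethylsilyl ether of 14
Conditions: 1-(trimethylsilyl)imidazole, CH2Cl2, rt
Reagents that add atoms: 1-(trimethylsilyl)imidazole, C[Si](C)(C)n1ccnc1
Why: Silyl transfer from the silylimidazole protects the hindered tertiary alcohol under neutral conditions that keep the acid-labile acetal (O-silylation).

Step 9
Reactants: 15 trimethylsilyl ether of 14
Product: 18 8,13-bis(benzyloxy)-14,15,16,17-tetranor-5β-labdan-1-one (C8 epimer mixture), via oxocarbenium ion 16 (not isolated), via C10 carbocation 17 (not isolated)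
Conditions: SnCl4 (2.5 equiv), CH2Cl2, −78 to −23 °C; aq. NaHCO3
Reagents that add atoms: none
Why: SnCl4 ionises the dibenzyl acetal to oxocarbenium ion 16, C9 of the C9=C10 alkene attacks C8 to give the tertiary C10 cation 17 inside a seven-membered ring, and the C1–C5 bond, aligned with the empty orbital and pushed by the silyloxy oxygen, shifts from C1 to C10 with loss of the silyl group, so that the seven-membered ring contracts to ring B while the cyclopentane C1–C5 takes up C10 and becomes ring A as its C1 ketone. The closest known reaction type is the pinacol-terminated Prins cyclisation (ring-enlarging cyclohexane annulation) of 1-alkenylcycloalkanol silyl ethers that carry a 3,3-dialkoxypropyl chain on the neighbouring ring carbon. Ring B closes in two stages, a seven-membered closure that is endo with respect to the alkene and exo with respect to the oxocarbenium ion, then ring contraction by the 1,2-shift, and ring A forms by that same 1,2-alkyl shift as a one-carbon ring expansion. C5 migrates with retention and is delivered to the face of C10 over which it already lies, which allows only the cis ring fusion (5-H and the C10 methyl on one face), and because C8 and C5 must add to the same face of the alkene to span a six-membered ring, the E geometry places the C11 chain cis to the C10 methyl; C8 forms without control and is erased in step 12. The step needs migration of C5 and not C2, secured by the chain that ties C5 to C8 and holds the C1–C5 bond over the cation and by the higher substitution of C5, and it needs acetal ionisation and ring closure to outrun ionisation of the tertiary allylic silyl ether, secured by the low temperature and the much greater lability of the acetal. Both C1 epimers of 15 should converge on 18 because C1 becomes trigonal.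

Step 10
Reactants: 18 8,13-bis(benzyloxy)-14,15,16,17-tetranor-5β-labdan-1-one
Product: 20 8,13-bis(benzyloxy)-14,15,16,17-tetranor-5β-labdane (C8 epimer mixture), via hydrazone 19 (not isolated)
Conditions: N2H4·H2O, KOH, diethylene glycol, 130 °C then 200 °C
Reagents that add atoms: none
Why: Wolff–Kishner reduction (Huang–Minlon procedure) removes the temporary C1 carbonyl through hydrazone 19; C1 has no epimerisable neighbour (C10 is quaternary) and benzyl ethers are stable to hot base.

Step 11
Reactants: 20 8,13-bis(benzyloxy)-14,15,16,17-tetranor-5β-labdane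
Product: 21 14,15,16,17-tetranor-5β-labdane-8,13-diol (C8 epimer mixture)
Conditions: H2 (1 atm), Pd/C, EtOAc/MeOH, rt
Reagents that add atoms: none
Why: Hydrogenolysis cleaves both benzyl ethers; no alkene is present at this stage.

Step 12
Reactants: 21 14,15,16,17-tetranor-5β-labdane-8,13-diol
Product: 22 8-oxo-14,15,16,17-tetranor-5β-labdan-13-al
Conditions: n-Pr4N[RuO4] (cat.), N-methylmorpholine N-oxide, 4 Å MS, CH2Cl2, rt
Reagents that add atoms: none
Why: Ley–Griffith oxidation converts the secondary alcohol (both C8 epimers converge on one ketone) and the primary alcohol to ketone and aldehyde under non-basic conditions that should not epimerise C9.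

Step 13
Reactants: 22 8-oxo-14,15,16,17-tetranor-5β-labdan-13-al
Product: 23 15,16,17-trinor-5β-labd-13-yn-8-one
Conditions: dimethyl (1-diazo-2-oxopropyl)phosphonate, K2CO3, MeOH, 0 °C to rt
Reagents that add atoms: dimethyl (1-diazo-2-oxopropyl)phosphonate, COP(=O)(OC)C(=[N+]=[N-])C(C)=O
Why: Ohira–Bestmann (Seyferth–Gilbert) homologation turns the aldehyde into the terminal alkyne; the hindered ketone reacts far more slowly with the diazophosphonate anion, and carbonate at this temperature should not enolise the congested C9 position.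

Step 14
Reactants: 23 15,16,17-trinor-5β-labd-13-yn-8-one
Product: 24 15,16-dinor-5β-labd-13-yn-8β-ol
Conditions: MeLi, CeCl3, THF, −78 °C; then 23; aq. NH4Cl
Reagents that add atoms: methyllithium, C[Li] (delivered as MeCeCl2)
Why: Organocerium 1,2-addition suppresses enolisation, and the methyl group should enter from the α face along the equatorial trajectory of the ring-B chair that has the C10 methyl axial and the C9 chain equatorial (the β face is blocked by the 1,3-diaxial C10 methyl, and the other chair has no open trajectory), giving 8α-methyl/8β-OH by analogy with angular-methyl-controlled additions to decalones.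

Step 15
Reactants: 24 15,16-dinor-5β-labd-13-yn-8β-ol
Product: 26 (13E)-5β-labd-13-ene-8β,15-diol, via alkenylalane 25 (not isolated)
Conditions: AlMe3 (4 equiv), Cp2ZrCl2 (0.3 equiv), CH2Cl2, 0 °C to rt; then n-BuLi, THF, −30 °C; (CH2O)n, rt; aq. work-up
Reagents that add atoms: trimethylaluminium, C[Al](C)C; formaldehyde (as paraformaldehyde), C=O
Why: Zr-catalysed carboalumination of the terminal alkyne (Negishi) adds methyl and aluminium syn with aluminium at the terminus, and the derived alanate reacts with formaldehyde with retention, so the 13E allylic alcohol should form with the methyl cis to CH2OH.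

Step 16
Reactants: 26 (13E)-5β-labd-13-ene-8β,15-diol
Product: 27 (13E)-8β-hydroxy-5β-labd-13-en-15-yl acetate
Conditions: Ac2O, pyridine, DMAP (cat.), CH2Cl2, 0 °C
Reagents that add atoms: acetic anhydride, CC(=O)OC(C)=O
Why: Acetylation of the primary allylic alcohol; the tertiary 8-OH, flanked by C9 and syn-axial to the C10 methyl, should not acylate under these conditions.

**Compound list**

1 | 3-methylcyclopent-2-en-1-one | CC1=CC(=O)CC1 | starting material
2 | allyl chloroformate | C=CCOC(Cl)=O | starting material
3 | lithium 3,3-dimethylcyclopent-1-en-1-olate | [Li+].[O-]C1=CC(C)(C)CC1 | intermediate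
4 | allyl 3,3-dimethylcyclopent-1-en-1-yl carbonate | C=CCOC(=O)OC1=CC(C)(C)CC1 | intermediate
5 | (2R)-2-allyl-3,3-dimethylcyclopentan-1-one | C=CC[C@H]1C(=O)CCC1(C)C | intermediate
6 | 3-[(1R)-2,2-dimethyl-5-oxocyclopentyl]propanal | O=CCC[C@H]1C(=O)CCC1(C)C | intermediate
7 | (2R)-2-[3,3-bis(benzyloxy)propyl]-3,3-dimethylcyclopentan-1-one | O=C1CCC(C)(C)[C@H]1CCC(OCc1ccccc1)OCc1ccccc1 | intermediate
8 | hex-4-yn-1-ol | CC#CCCCO | starting material
9 | [(hex-4-yn-1-yloxy)methyl]benzene | CC#CCCCOCc1ccccc1 | intermediate
10 | chlorobis(cyclopentadienyl)[(2E)-6-(benzyloxy)hex-2-en-2-yl]zirconium | C/C(=C\CCCOCc1ccccc1)[Zr](Cl)(C1C=CC=C1)C1C=CC=C1 | intermediate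
11 | {[(4E)-5-iodohex-4-en-1-yl]oxy}methylbenzene | C/C(I)=C\CCCOCc1ccccc1 | intermediate
12 | [(2Z)-6-(benzyloxy)hex-2-en-2-yl]lithium | C/C([Li])=C\CCCOCc1ccccc1 | intermediate
13 | [(2E)-6-(benzyloxy)hex-2-en-2-yl]cerium dichloride | C/C(=C\CCCOCc1ccccc1)[Ce](Cl)Cl | intermediate
14 | (1S,2R)-1-[(2E)-6-(benzyloxy)hex-2-en-2-yl]-2-[3,3-bis(benzyloxy)propyl]-3,3-dimethylcyclopentan-1-ol (alkenyl trans to the C5 chain) | C/C(=C\CCCOCc1ccccc1)[C@]1(O)CCC(C)(C)[C@H]1CCC(OCc1ccccc1)OCc1ccccc1 | intermediate
15 | trimethylsilyl ether of 14 | C/C(=C\CCCOCc1ccccc1)[C@]1(O[Si](C)(C)C)CCC(C)(C)[C@H]1CCC(OCc1ccccc1)OCc1ccccc1 | intermediate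
16 | O-benzyl oxocarbenium ion at C8 derived from 15 | C/C(=C\CCCOCc1ccccc1)[C@]1(O[Si](C)(C)C)CCC(C)(C)[C@H]1CCC=[O+]Cc1ccccc1 | intermediate
17 | C10 tertiary carbocation in the trans-fused bicyclo[5.3.0]decane (C1 silyloxy, C8 benzyloxy, C9 chain) | C[C+]1[C@@H](CCCOCc3ccccc3)C(OCc3ccccc3)CC[C@@H]2C(C)(C)CC[C@@]12O[Si](C)(C)C | intermediate
18 | 8,13-bis(benzyloxy)-14,15,16,17-tetranor-5β-labdan-1-one: cis-decalone, 5β-H, 10β-methyl, 9β-chain, both C8 epimers | c1ccccc1COCCC[C@@H]1[C@@]2(C)C(=O)CCC(C)(C)[C@H]2CCC1OCc1ccccc1 | intermediate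
19 | hydrazone of 18 | c1ccccc1COCCC[C@@H]1[C@@]2(C)C(=NN)CCC(C)(C)[C@H]2CCC1OCc1ccccc1 | intermediate
20 | 8,13-bis(benzyloxy)-14,15,16,17-tetranor-5β-labdane (both C8 epimers) | c1ccccc1COCCC[C@@H]1[C@@]2(C)CCCC(C)(C)[C@H]2CCC1OCc1ccccc1 | intermediate
21 | 14,15,16,17-tetranor-5β-labdane-8,13-diol (both C8 epimers) | OCCC[C@@H]1[C@@]2(C)CCCC(C)(C)[C@H]2CCC1O | intermediate
22 | 8-oxo-14,15,16,17-tetranor-5β-labdan-13-al | O=CCC[C@@H]1[C@@]2(C)CCCC(C)(C)[C@H]2CCC1=O | intermediate
23 | 15,16,17-trinor-5β-labd-13-yn-8-one | C#CCC[C@@H]1[C@@]2(C)CCCC(C)(C)[C@H]2CCC1=O | intermediate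
24 | 15,16-dinor-5β-labd-13-yn-8β-ol (8α-methyl) | C#CCC[C@@H]1[C@@]2(C)CCCC(C)(C)[C@H]2CC[C@]1(C)O | intermediate
25 | (13E)-14-(dimethylalumanyl)-15-nor-5β-labd-13-en-8β-yl dimethylaluminium alkoxide | C[Al](C)/C=C(\C)CC[C@@H]1[C@@]2(C)CCCC(C)(C)[C@H]2CC[C@]1(C)O[Al](C)C | intermediate
26 | (13E)-5β-labd-13-ene-8β,15-diol | OC/C=C(\C)CC[C@@H]1[C@@]2(C)CCCC(C)(C)[C@H]2CC[C@]1(C)O | intermediate
27 | (13E)-8β-hydroxy-5β-labd-13-en-15-yl acetate, (5R,8S,9R,10S) | CC(=O)OC/C=C(\C)CC[C@@H]1[C@@]2(C)CCCC(C)(C)[C@H]2CC[C@]1(C)O | target

**Step count**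

Total: 16 steps. Longest linear sequence: 14 steps (steps 1–4 and 7–16); the vinyl iodide branch is steps 5–6.

**Steps most likely to fail**

Step 9. Ionisation of the tertiary allylic silyl ether by SnCl4, or loss of a proton from the C10 cation, may outrun the seven-membered Prins closure and the 1,2-shift. The fallback changes the initiator from an acetal-derived oxocarbenium ion to a Lewis-acid-bound aldehyde (carbonyl-ene-type Prins initiation with the proton-scavenging Me2AlCl), and oxidises the chain only after C1 has been built. It sets out from 5 and comes back at 21. Addition of alkenylcerium 13 to 5 (as in step 7) should give (1S,2R)-2-allyl-1-[(2E)-6-(benzyloxy)hex-2-en-2-yl]-3,3-dimethylcyclopentan-1-ol F1. Et3SiOTf/2,6-lutidine should give its triethylsilyl ether F2. 9-BBN, then NaOH/H2O2, should hydroborate only the terminal alkene and give the primary alcohol F3. Dess–Martin oxidation should give the aldehyde F4. Me2AlCl (CH2Cl2, −78 °C), then dilute acid, should give the hydroxy ketone F5 by the same Prins closure and 1,2-shift, with oxygen left as a free 8-hydroxyl. Wolff–Kishner reduction should give the alcohol F6, and hydrogenolysis (H2, Pd/C) of its benzyl ether gives 21.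

Step 14. Poor facial selectivity (methyl entering from the β face through the other ring-B chair) or enolisation of the hindered ketone may erode the C8 configuration. The fallback inverts the polarity of the bond formation at C8, so that oxygen and not carbon is placed on the more accessible face. It sets out from 23 and comes back at 24. Wittig methylenation (Ph3P=CH2, THF) should give the exocyclic alkene 15,16-dinor-5β-labd-8(17)-en-13-yne F7. m-CPBA, which follows the same steric bias as the nucleophile, should then give the 8β,17-epoxide F8. LiAlH4 opens it at the CH2 terminus and gives 24. This fallback is the right one if the nucleophile prefers the β face; if it merely shows low selectivity, the epimers are separated at 24.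

Step 2. Enantioselectivity may be insufficient when a tertiary α-stereocentre is formed next to a quaternary carbon, and enolisation may erode it further. The fallback replaces the palladium-catalysed allylation by a ligand-controlled enantioselective alkylation of the achiral lithium enolate. It sets out from 1 and comes back at 5. Me2CuLi addition to 1 with Me3SiCl trapping should give 3,3-dimethyl-1-(trimethylsilyloxy)cyclopent-1-ene F9. MeLi·LiBr regenerates enolate 3 free of copper, and allyl bromide in the presence of a stoichiometric chiral tetradentate amine ligand (toluene, −45 °C) should give 5.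

**Further compounds**

F1 | step 9 | (1S,2R)-2-allyl-1-[(2E)-6-(benzyloxy)hex-2-en-2-yl]-3,3-dimethylcyclopentan-1-ol | C/C(=C\CCCOCc1ccccc1)[C@]1(O)CCC(C)(C)[C@H]1CC=C
F2 | step 9 | triethylsilyl ether of F1 | C/C(=C\CCCOCc1ccccc1)[C@]1(O[Si](CC)(CC)CC)CCC(C)(C)[C@H]1CC=C
F3 | step 9 | 3-{(1R,2S)-2-[(2E)-6-(benzyloxy)hex-2-en-2-yl]-5,5-dimethyl-2-(triethylsilyloxy)cyclopentyl}propan-1-ol | C/C(=C\CCCOCc1ccccc1)[C@]1(O[Si](CC)(CC)CC)CCC(C)(C)[C@H]1CCCO
F4 | step 9 | 3-{(1R,2S)-2-[(2E)-6-(benzyloxy)hex-2-en-2-yl]-5,5-dimethyl-2-(triethylsilyloxy)cyclopentyl}propanal | C/C(=C\CCCOCc1ccccc1)[C@]1(O[Si](CC)(CC)CC)CCC(C)(C)[C@H]1CCC=O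
F5 | step 9 | 13-(benzyloxy)-8-hydroxy-14,15,16,17-tetranor-5β-labdan-1-one (both C8 epimers) | c1ccccc1COCCC[C@@H]1[C@@]2(C)C(=O)CCC(C)(C)[C@H]2CCC1O
F6 | step 9 | 13-(benzyloxy)-14,15,16,17-tetranor-5β-labdan-8-ol (both C8 epimers) | c1ccccc1COCCC[C@@H]1[C@@]2(C)CCCC(C)(C)[C@H]2CCC1O
F7 | step 14 | 15,16-dinor-5β-labd-8(17)-en-13-yne | C#CCC[C@@H]1[C@@]2(C)CCCC(C)(C)[C@H]2CCC1=C
F8 | step 14 | 8β,17-epoxy-15,16-dinor-5β-labd-13-yne | C#CCC[C@@H]1[C@@]2(C)CCCC(C)(C)[C@H]2CC[C@@]13CO3
F9 | step 2 | 3,3-dimethyl-1-(trimethylsilyloxy)cyclopent-1-ene | C[Si](C)(C)OC1=CC(C)(C)CC1
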